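The cycloheptane is cut at C2–C3 and C6–C7: C6, C5, C4 and C3 become the four carbons of a 2,3-disubstituted furan, C7–C1–C2 an oxyallyl unit, and the tertiary C6 oxygen, 1,4-related to the C3 methylene, is the furan oxygen. A single amine-catalysed (4+3) cycloaddition forms both bonds, closes the seven-membered ring across a temporary C3–O–C6 bridge and sets the C6 configuration, from which all other centres are then derived. Its precursors are 2-[(4-methoxyphenoxy)methyl]-3-methylfuran and (E)-4-(triethylsilyloxy)penta-2,4-dienal. The bridge is later opened by β-elimination from the C1 ketone, which frees the C6 hydroxyl and leaves C3 as the ring methylene.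

Key step: step 5

Assumptions and conventions
- Locants C1–C7 are those of the cycloheptane of the target: C1 lactone O–CH, C2 CH bearing the lactone carbon, C3 CH2, C4 CHOH, C5 CHMe, C6 C(OH), C7 CH–O-ester. α is the face of this ring that carries the C6 oxygen (the face of the oxygen bridge), β the other face. PMP = 4-methoxyphenyl, TBS = tert-butyldimethylsilyl.
- The catalyst is defined as the enantiomer that gives the drawn configuration of 10; in the usual model the benzyl group shields one face of the E-iminium ion.
- The furfuryl oxygen is carried as its PMP ether rather than as a silyl ether: three different silyl ethers are needed after the key step, and the late unmasking of this oxygen must be orthogonal to them and survive hydrogenation. The carbon skeleton of the furan is unchanged.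
- Compounds 1, 4, 34, 38, the catalyst and all reagents are taken as commercial.

Step 1
Reactants: 1 methyl 3-methylfuran-2-carboxylate
Product: 2 (3-methylfuran-2-yl)methanol
Conditions: LiAlH4, Et2O, 0 °C
Reagents that add atoms: none
Why: Hydride reduction of the ester (LiAlH4 reduction) gives the primary furfuryl alcohol and creates no stereocentre.

Step 2
Reactants: 2 (3-methylfuran-2-yl)methanol
Product: 3 2-[(4-methoxyphenoxy)methyl]-3-methylfuran
Conditions: 4-methoxyphenol, PPh3, diisopropyl azodicarboxylate, THF, 0 °C → rt
Reagents that add atoms: 4-methoxyphenol, COc1ccc(O)cc1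
Why: Mitsunobu etherification of the activated primary alcohol with the phenol gives an aryl ether that is inert to acid, base, hydride, fluoride and hydrogenation and is removed oxidatively in step 22.

Step 3
Reactants: 4 2-methylfuran
Product: 6 (E)-4-oxopent-2-enal, via (Z)-4-oxopent-2-enal 5 (not isolated)
Conditions: NBS, NaHCO3, acetone/H2O, −15 °C; then pyridine, rt
Reagents that add atoms: water, O
Why: Bromination–hydration of the furan (oxidative furan ring opening) gives the cis-enedicarbonyl compound, which pyridine isomerises by reversible conjugate addition to the more stable E isomer.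

Step 4
Reactants: 6 (E)-4-oxopent-2-enal
Product: 7 (E)-4-(triethylsilyloxy)penta-2,4-dienal
Conditions: Et3SiOTf, Et3N, CH2Cl2, 0 °C
Reagents that add atoms: triethylsilyl trifluoromethanesulfonate, CC[Si](CC)(CC)OS(=O)(=O)C(F)(F)F
Why: Soft enolisation with silyl triflate and amine (silyl enol ether formation) can only occur at the methyl ketone, since the aldehyde has no sp3 α-hydrogen, and leaves the E alkene untouched.

Step 5
Reactants: 3 2-[(4-methoxyphenoxy)methyl]-3-methylfuran; 7 (E)-4-(triethylsilyloxy)penta-2,4-dienal
Product: 10 bicyclic keto aldehyde (C2 side chain β), via iminium trifluoroacetate 8 (not isolated), via bicyclic enamine 9 (not isolated)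
Conditions: cis-5-benzyl-2-tert-butyl-3-methylimidazolidin-4-one·CF3CO2H (20 mol%, whichever enantiomer leads to 10), CH2Cl2, −78 °C; then H2O
Reagents that add atoms: water, O
Why: Condensation of the amine salt with 7 gives iminium ion 8, an amino-stabilised 2-siloxyallyl cation; the free α-carbon of 3 adds to its β-carbon (C2) on the face left open by the benzyl group, the silyl enol ether terminus (C7) then attacks the furanium ion at its substituted carbon (C6), and loss of the silyl group and hydrolysis of enamine 9 release 10 and the catalyst. The closest known reaction type is the imidazolidinone-catalysed (4+3) cycloaddition of 4-silyloxypentadienals with 2,5-disubstituted furans; the present furan has one free α-position, which is the point of extension. The second bond closes the cycloheptene ring in a 7-(enolendo)-exo-trig mode, which is at the same time a 6-(enolendo)-endo-trig closure of the oxane ring through the bridging oxygen. C2 is set by catalyst control of the iminium face, C3 follows from the compact arrangement that places the side chain trans to the oxygen bridge, and C6 is fixed because the bridge can only span one face. The step needs enantiofacial control (catalyst), first attack by the free rather than the substituted furan α-carbon (less hindered, and it leads to the more substituted oxocarbenium ion) and ring closure faster than proton loss from the furanium ion; the low temperature, the weakly basic counter-ion and an enol ether that stays silylated until closure are meant to secure the last point.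

Step 6
Reactants: 10 bicyclic keto aldehyde
Product: 12 bicyclic keto ester, via carboxylic acid 11 (not isolated)
Conditions: NaClO2, NaH2PO4, 2-methylbut-2-ene, t-BuOH/H2O, 0 °C; then Me3SiCHN2, MeOH/toluene, 0 °C
Reagents that add atoms: sodium chlorite, [Na+].[O-]Cl=O; trimethylsilyldiazomethane, C[Si](C)(C)C=[N+]=[N-]
Why: Pinnick oxidation converts only the aldehyde (hypochlorite is scavenged, so the strained alkene and the aryl ether survive) and esterification with the diazo reagent gives the methyl ester under neutral conditions without touching C2.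

Step 7
Reactants: 12 bicyclic keto ester
Product: 13 C1 dimethyl ketal
Conditions: HC(OMe)3, MeOH, pyridinium p-toluenesulfonate (cat.), 40 °C
Reagents that add atoms: trimethyl orthoformate, COC(OC)OC; methanol, CO
Why: Acid-catalysed ketalisation with the orthoformate as water scavenger masks the C1 ketone, which borane would reduce in step 8 and which could not be told apart from the C4 ketone in step 10.

Step 8
Reactants: 13 C1 dimethyl ketal
Product: 15 C4 α-alcohol (C5 methyl β), via C4 alkylborane 14 (not isolated)
Conditions: BH3·THF, THF, 0 °C; then NaBO3·4H2O, H2O, rt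
Reagents that add atoms: sodium perborate, [Na+].[O-]OB=O
Why: Hydroboration–oxidation adds H and B syn from the exo (α) face of the strained bicyclic alkene, the endo face being covered by the three-carbon bridge and its axial methoxy group, with boron on the less substituted C4, so the C4 hydroxyl is α and the C5 methyl is pushed to the endo (β) position.

Step 9
Reactants: 15 C4 α-alcohol
Product: 17 C4 ketone (C5 methyl α), via C5 β-methyl ketone 16 (not isolated)
Conditions: Dess–Martin periodinane, NaHCO3, CH2Cl2, rt; then K2CO3, MeOH, rt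
Reagents that add atoms: none
Why: Dess–Martin oxidation gives the C4 ketone, and base-mediated epimerisation through its enolate moves the C5 methyl from the congested endo position beneath the ketal to the exo (α) position, the thermodynamic epimer.

Step 10
Reactants: 17 C4 ketone
Product: 18 C4 β-alcohol
Conditions: NaBH4, MeOH, −20 °C
Reagents that add atoms: none
Why: In this borohydride reduction hydride attacks the bicyclic ketone from the open exo face, so the new hydroxyl is endo (β), trans to the C5 methyl.

Step 11
Reactants: 18 C4 β-alcohol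
Product: 19 C4 β-TBS ether
Conditions: t-BuMe2SiOTf, 2,6-lutidine, CH2Cl2, −78 °C
Reagents that add atoms: tert-butyldimethylsilyl trifluoromethanesulfonate, CC(C)(C)[Si](C)(C)OS(=O)(=O)C(F)(F)F
Why: Silylation with the silyl triflate and a hindered pyridine protects the hindered endo alcohol at low temperature under non-nucleophilic conditions, before it can engage the neighbouring ketal or the ester.

Step 12
Reactants: 19 C4 β-TBS ether
Product: 20 C1 ketone
Conditions: pyridinium p-toluenesulfonate, acetone/H2O, 40 °C
Reagents that add atoms: water, O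
Why: Mild acid hydrolysis of the dimethyl ketal (acetal hydrolysis) returns the C1 ketone while the secondary TBS ether and the aryl ether are stable.

Step 13
Reactants: 20 C1 ketone
Product: 22 C7 α-silyloxy ketone, via triethylsilyl enol ether 21 (not isolated)
Conditions: LiN(i-Pr)2, Et3SiCl, THF, −78 °C; then mCPBA, NaHCO3, CH2Cl2, −20 °C
Reagents that add atoms: chlorotriethylsilane, CC[Si](Cl)(CC)CC; 3-chloroperoxybenzoic acid, OOC(=O)c1cccc(Cl)c1
Why: In this Rubottom oxidation kinetic deprotonation takes the axial hydrogen of the C7 methylene rather than the C2 methine, and the peracid epoxidises the enol ether from the convex face, away from the two-carbon bridge and its endo silyloxy group, so that after 1,4-silyl migration the C7 silyloxy group is axial (α).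

Step 14
Reactants: 22 C7 α-silyloxy ketone
Product: 24 cycloheptenone, via trimethylsilyl enol ether 23 (not isolated)
Conditions: Me3SiOTf, Et3N, CH2Cl2, 0 °C → rt
Reagents that add atoms: trimethylsilyl trifluoromethanesulfonate, C[Si](C)(C)OS(=O)(=O)C(F)(F)F
Why: In this E1cB-type bridge opening (retro-oxa-Michael) soft enolisation can remove only the axial C2–H, the C7–H being equatorial and misaligned, and silyl triflate activation of the bridge oxygen lets the enol ether expel the C3–O bond, which gives the enone and traps the C6 alkoxide as its silyl ether so that it cannot add back.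

Step 15
Reactants: 24 cycloheptenone
Product: 25 cycloheptanone (C2 side chain α)
Conditions: H2 (1 atm), Pd/C, EtOAc, rt
Reagents that add atoms: none
Why: In this catalytic hydrogenation of the enone the C7 silyloxy group is expected to be pseudo-axial on the α face and the C4 silyloxy group pseudo-equatorial, with the C5 methyl and the C6 oxygen also on the α face, so hydrogen should be delivered to the β face and the C2 side chain ends up α.

Step 16
Reactants: 25 cycloheptanone
Product: 27 cis-fused lactone, via C1 α-hydroxy ester 26 (not isolated)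
Conditions: LiBH(s-Bu)3, THF, −78 °C; then aq. NH4Cl, rt
Reagents that add atoms: none
Why: In this reduction by a bulky trialkylborohydride hydride approaches C1 from the β face, anti to both α-substituents (C2 side chain and C7 silyloxy group), and the resulting α alkoxide closes onto the ester to give the cis-fused γ-lactone (lactonisation).

Step 17
Reactants: 27 cis-fused lactone
Product: 30 α-methylene lactone, via Mannich base 28 (not isolated), via trimethylammonium iodide 29 (not isolated)
Conditions: LiN(i-Pr)2, THF, −78 °C; dimethyl(methylidene)ammonium iodide; then MeI, THF, rt; then aq. NaHCO3, EtOAc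
Reagents that add atoms: dimethyl(methylidene)ammonium iodide, C=[N+](C)C.[I-]
Why: In this α-methylenation by the Mannich route the lactone enolate, the only enolisable carbonyl present, is aminomethylated, and quaternisation followed by base-induced elimination gives the exocyclic alkene.

Step 18
Reactants: 30 α-methylene lactone
Product: 31 C6,C7 cis-diol
Conditions: pyridinium p-toluenesulfonate, MeOH, rt
Reagents that add atoms: none
Why: Acid-catalysed methanolysis (selective desilylation) removes the tertiary trimethylsilyl and the secondary triethylsilyl ether while the more robust TBS ether stays.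

Step 19
Reactants: 31 C6,C7 cis-diol
Product: 32 C7 ketone
Conditions: Dess–Martin periodinane, NaHCO3, CH2Cl2, 0 °C → rt
Reagents that add atoms: none
Why: Dess–Martin oxidation of the only secondary alcohol gives the α-hydroxy ketone, since the tertiary C6 hydroxyl cannot be oxidised.

Step 20
Reactants: 32 C7 ketone
Product: 33 C6,C7 trans-diol
Conditions: Me4NBH(OAc)3, MeCN/AcOH, −30 °C
Reagents that add atoms: none
Why: In this hydroxyl-directed triacetoxyborohydride reduction (Saksena–Evans reduction) the C6 hydroxyl binds boron and delivers hydride to the α face of the C7 ketone, so the new hydroxyl is β, trans to the C6 hydroxyl.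

Step 21
Reactants: 33 C6,C7 trans-diol; 34 3-methylbutanoic acid
Product: 35 C7 3-methylbutanoate
Conditions: 2,4,6-trichlorobenzoyl chloride, Et3N, THF; then 4-(dimethylamino)pyridine, toluene, rt
Reagents that add atoms: none
Why: Yamaguchi esterification acylates the secondary C7 hydroxyl through the mixed anhydride, the tertiary C6 hydroxyl being too hindered to react.

Step 22
Reactants: 35 C7 3-methylbutanoate
Product: 36 primary alcohol
Conditions: Ce(NH4)2(NO3)6, pyridine, MeCN/H2O, 0 °C
Reagents that add atoms: none
Why: Oxidative dearylation by the ceric salt converts the electron-rich aryl ether to the quinone and liberates the primary alcohol without touching the silyl ether, the esters or the electron-poor alkene.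

Step 23
Reactants: 36 primary alcohol
Product: 37 aldehyde
Conditions: Dess–Martin periodinane, NaHCO3, CH2Cl2, rt
Reagents that add atoms: none
Why: Dess–Martin oxidation of the primary alcohol gives an aldehyde that cannot enolise because its α-carbon is fully substituted, and the still protected C4 oxygen cannot form a lactol with it.

Step 24
Reactants: 37 aldehyde; 38 (E)-1-bromoprop-1-ene
Product: 39 allylic alcohol
Conditions: CrCl2, NiCl2 (cat.), DMF, rt
Reagents that add atoms: none
Why: In this Nozaki–Hiyama–Kishi reaction the alkenylchromium reagent, formed with retention of the E geometry, adds only to the aldehyde and leaves lactone, ester and free tertiary hydroxyl untouched; the new carbinol centre is removed in step 25.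

Step 25
Reactants: 39 allylic alcohol
Product: 40 enone silyl ether
Conditions: MnO2, CH2Cl2, rt
Reagents that add atoms: none
Why: Allylic oxidation with MnO2 converts the allylic alcohol to the E enone and leaves the tertiary hydroxyl alone.

Step 26
Reactants: 40 enone silyl ether
Product: 41 CNP0186412.1
Conditions: HF·pyridine, pyridine, THF, 0 °C → rt
Reagents that add atoms: none
Why: Fluoride-mediated desilylation under buffered, weakly acidic conditions removes the last silyl ether without acyl migration or conjugate addition to the two Michael acceptors.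

Compound list
1 | methyl 3-methylfuran-2-carboxylate | COC(=O)c1occc1C | starting material
2 | (3-methylfuran-2-yl)methanol | Cc1ccoc1CO | intermediate
3 | 2-[(4-methoxyphenoxy)methyl]-3-methylfuran | Cc1ccoc1COc1ccc(OC)cc1 | intermediate
4 | 2-methylfuran | Cc1ccco1 | starting material
5 | (Z)-4-oxopent-2-enal (not isolated) | CC(=O)/C=C\C=O | intermediate
6 | (E)-4-oxopent-2-enal | CC(=O)/C=C/C=O | intermediate
7 | (E)-4-(triethylsilyloxy)penta-2,4-dienal | C=C(O[Si](CC)(CC)CC)/C=C/C=O | intermediate
8 | iminium trifluoroacetate from 7 and the cis-imidazolidinone, catalyst stereochemistry not shown here or in 9 (not isolated) | C=C(O[Si](CC)(CC)CC)/C=C/C=[N+]1C(C(C)(C)C)N(C)C(=O)C1Cc1ccccc1.[O-]C(=O)C(F)(F)F | intermediate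
9 | bicyclic enamine, the cycloadduct still bound to the catalyst through its C2 side chain (not isolated) | O=C1[C@@H](/C=C/N3C(C(C)(C)C)N(C)C(=O)C3Cc3ccccc3)[C@H]2C=C(C)[C@@](O2)(COc3ccc(OC)cc3)C1 | intermediate
10 | 1-[(4-methoxyphenoxy)methyl]-7-methyl-4-(2-oxoethyl)-8-oxabicyclo[3.2.1]oct-6-en-3-one (C3–O–C6 bridge, C2 side chain β) | O=C1[C@@H](CC=O)[C@H]2C=C(C)[C@@](O2)(COc3ccc(OC)cc3)C1 | intermediate
11 | carboxylic acid from 10, CH2CO2H on C2 (not isolated) | O=C1[C@@H](CC(=O)O)[C@H]2C=C(C)[C@@](O2)(COc3ccc(OC)cc3)C1 | intermediate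
12 | methyl ester of 11 (bicyclic keto ester) | O=C1[C@@H](CC(=O)OC)[C@H]2C=C(C)[C@@](O2)(COc3ccc(OC)cc3)C1 | intermediate
13 | C1 dimethyl ketal of 12 | COC1(OC)[C@@H](CC(=O)OC)[C@H]2C=C(C)[C@@](O2)(COc3ccc(OC)cc3)C1 | intermediate
14 | C4 α-alkylborane of 13, C5 methyl β (not isolated) | COC1(OC)[C@@H](CC(=O)OC)[C@H]2[C@H](B)[C@@H](C)[C@@](O2)(COc3ccc(OC)cc3)C1 | intermediate
15 | C4 α-alcohol, C5 methyl β, C1 ketal | COC1(OC)[C@@H](CC(=O)OC)[C@H]2[C@H](O)[C@@H](C)[C@@](O2)(COc3ccc(OC)cc3)C1 | intermediate
16 | C4 ketone, C5 methyl β (not isolated) | COC1(OC)[C@@H](CC(=O)OC)[C@H]2C(=O)[C@@H](C)[C@@](O2)(COc3ccc(OC)cc3)C1 | intermediate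
17 | C4 ketone, C5 methyl α | COC1(OC)[C@@H](CC(=O)OC)[C@H]2C(=O)[C@H](C)[C@@](O2)(COc3ccc(OC)cc3)C1 | intermediate
18 | C4 β-alcohol, C5 methyl α | COC1(OC)[C@@H](CC(=O)OC)[C@H]2[C@@H](O)[C@H](C)[C@@](O2)(COc3ccc(OC)cc3)C1 | intermediate
19 | C4 β-TBS ether of 18 | COC1(OC)[C@@H](CC(=O)OC)[C@H]2[C@@H](O[Si](C)(C)C(C)(C)C)[C@H](C)[C@@](O2)(COc3ccc(OC)cc3)C1 | intermediate
20 | bicyclic C1 ketone, C4 β-OTBS | O=C1[C@@H](CC(=O)OC)[C@H]2[C@@H](O[Si](C)(C)C(C)(C)C)[C@H](C)[C@@](O2)(COc3ccc(OC)cc3)C1 | intermediate
21 | C1(OSiEt3)=C7 enol ether of 20 (not isolated) | CC[Si](CC)(CC)OC1[C@@H](CC(=O)OC)[C@H]2[C@@H](O[Si](C)(C)C(C)(C)C)[C@H](C)[C@@](O2)(COc3ccc(OC)cc3)C=1 | intermediate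
22 | bicyclic C1 ketone with C7 α-triethylsilyloxy group | O=C1[C@@H](CC(=O)OC)[C@H]2[C@@H](O[Si](C)(C)C(C)(C)C)[C@H](C)[C@@](O2)(COc3ccc(OC)cc3)[C@@H]1O[Si](CC)(CC)CC | intermediate
23 | C1(OSiMe3)=C2 enol ether of 22 (not isolated) | C[Si](C)(C)OC1=C(CC(=O)OC)[C@H]2[C@@H](O[Si](C)(C)C(C)(C)C)[C@H](C)[C@@](O2)(COc3ccc(OC)cc3)[C@@H]1O[Si](CC)(CC)CC | intermediate
24 | ring-opened cyclohept-2-enone: CH2CO2Me on C2, C4 β-OTBS, C5 α-Me, C6 α-OSiMe3 and CH2OPMP, C7 α-OSiEt3 | O=C1C(CC(=O)OC)=C[C@@H](O[Si](C)(C)C(C)(C)C)[C@H](C)[C@@](O[Si](C)(C)C)(COc2ccc(OC)cc2)[C@@H]1O[Si](CC)(CC)CC | intermediate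
25 | cycloheptanone, as 24 with C2–C3 saturated and the C2 side chain α | O=C1[C@H](CC(=O)OC)C[C@@H](O[Si](C)(C)C(C)(C)C)[C@H](C)[C@@](O[Si](C)(C)C)(COc2ccc(OC)cc2)[C@@H]1O[Si](CC)(CC)CC | intermediate
26 | C1 α-hydroxy ester from 25 (not isolated) | O[C@@H]1[C@H](CC(=O)OC)C[C@@H](O[Si](C)(C)C(C)(C)C)[C@H](C)[C@@](O[Si](C)(C)C)(COc2ccc(OC)cc2)[C@@H]1O[Si](CC)(CC)CC | intermediate
27 | cis-fused γ-lactone (C1 O α, C2 α) | C1C(=O)O[C@@H]2[C@H]1C[C@@H](O[Si](C)(C)C(C)(C)C)[C@H](C)[C@@](O[Si](C)(C)C)(COc3ccc(OC)cc3)[C@@H]2O[Si](CC)(CC)CC | intermediate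
28 | α-(dimethylaminomethyl) lactone (not isolated) | CN(C)CC1C(=O)O[C@@H]2[C@H]1C[C@@H](O[Si](C)(C)C(C)(C)C)[C@H](C)[C@@](O[Si](C)(C)C)(COc3ccc(OC)cc3)[C@@H]2O[Si](CC)(CC)CC | intermediate
29 | methiodide of 28 (not isolated) | C[N+](C)(C)CC1C(=O)O[C@@H]2[C@H]1C[C@@H](O[Si](C)(C)C(C)(C)C)[C@H](C)[C@@](O[Si](C)(C)C)(COc3ccc(OC)cc3)[C@@H]2O[Si](CC)(CC)CC.[I-] | intermediate
30 | α-methylene γ-lactone, C4 β-OTBS, C6 α-OSiMe3, C7 α-OSiEt3 | C=C1C(=O)O[C@@H]2[C@H]1C[C@@H](O[Si](C)(C)C(C)(C)C)[C@H](C)[C@@](O[Si](C)(C)C)(COc3ccc(OC)cc3)[C@@H]2O[Si](CC)(CC)CC | intermediate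
31 | C6 α, C7 α diol | C=C1C(=O)O[C@@H]2[C@H]1C[C@@H](O[Si](C)(C)C(C)(C)C)[C@H](C)[C@@](O)(COc3ccc(OC)cc3)[C@@H]2O | intermediate
32 | C7 ketone with C6 α-hydroxyl | C=C1C(=O)O[C@@H]2[C@H]1C[C@@H](O[Si](C)(C)C(C)(C)C)[C@H](C)[C@@](O)(COc3ccc(OC)cc3)C2=O | intermediate
33 | C6 α, C7 β diol | C=C1C(=O)O[C@@H]2[C@H]1C[C@@H](O[Si](C)(C)C(C)(C)C)[C@H](C)[C@@](O)(COc3ccc(OC)cc3)[C@H]2O | intermediate
34 | 3-methylbutanoic acid | CC(C)CC(=O)O | starting material
35 | C7 β 3-methylbutanoate of 33 | C=C1C(=O)O[C@@H]2[C@H]1C[C@@H](O[Si](C)(C)C(C)(C)C)[C@H](C)[C@@](O)(COc3ccc(OC)cc3)[C@H]2OC(=O)CC(C)C | intermediate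
36 | C6 hydroxymethyl compound (aryl ether removed) | C=C1C(=O)O[C@@H]2[C@H]1C[C@@H](O[Si](C)(C)C(C)(C)C)[C@H](C)[C@@](O)(CO)[C@H]2OC(=O)CC(C)C | intermediate
37 | C6 aldehyde | C=C1C(=O)O[C@@H]2[C@H]1C[C@@H](O[Si](C)(C)C(C)(C)C)[C@H](C)[C@@](O)(C=O)[C@H]2OC(=O)CC(C)C | intermediate
38 | (E)-1-bromoprop-1-ene | C/C=C/Br | starting material
39 | C6 (E)-1-hydroxybut-2-enyl compound (both carbinol epimers) | C=C1C(=O)O[C@@H]2[C@H]1C[C@@H](O[Si](C)(C)C(C)(C)C)[C@H](C)[C@@](O)(C(O)/C=C/C)[C@H]2OC(=O)CC(C)C | intermediate
40 | C6 (E)-but-2-enoyl compound, C4 β-OTBS | C=C1C(=O)O[C@@H]2[C@H]1C[C@@H](O[Si](C)(C)C(C)(C)C)[C@H](C)[C@@](O)(C(=O)/C=C/C)[C@H]2OC(=O)CC(C)C | intermediate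
41 | CNP0186412.1 | C=C1C(=O)O[C@@H]2[C@H]1C[C@@H](O)[C@H](C)[C@@](O)(C(=O)/C=C/C)[C@H]2OC(=O)CC(C)C | target

Total step count: 26. Longest linear sequence: 24 steps (steps 1 and 2, then 5 to 26).

Steps most likely to fail

Step 5. After the first C–C bond the furanium ion may lose the proton at C3 and rearomatise, so that only conjugate (Friedel–Crafts) alkylation of the furan results. The silyl enol ether may also be protonated off before it can close the ring, and facial control by the catalyst may erode with this furan. Fallback: starting from furan 3, the oxyallyl cation generated from methyl 5-bromo-4-oxopentanoate with Et3N in 2,2,2-trifluoroethanol is trapped in a (4+3) cycloaddition. This α-halo ketone route is established for furans with free α-positions. After separation from regio- and diastereomers it should give racemic keto ester F1. The enantiomers are separated by preparative chromatography on a chiral stationary phase, which comes back to the route at 12 and makes steps 3 to 6 unnecessary.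

Step 14. The enol ether may form without expelling the C3–O bond, which overlaps only partly with the enol π system in the bicycle, or enolisation may occur toward C7 and open the bridge at C6.

Step 15. Hydrogen may be delivered to the wrong face of the C2=C3 bond, leaving the C2 side chain β. Fallback: starting from enone 24, 1,2-reduction under Luche conditions (NaBH4, CeCl3, MeOH) gives allylic alcohol F2, with hydride anti to the C7 silyloxy group. F2 lactonises on work-up to β,γ-unsaturated lactone F3, and 1,8-diazabicyclo[5.4.0]undec-7-ene moves the double bond into conjugation to give butenolide F4. Hydrogenation over Pd/C then adds hydrogen to C2 from the face of the C1 hydrogen, the usual outcome for ring-fused butenolides, and comes back to the route at the cis-fused lactone 27.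

Further compounds
F1 | step 5 | racemic form of keto ester 12 | O=C1C(CC(=O)OC)C2C=C(C)C(O2)(COc3ccc(OC)cc3)C1
F2 | step 15 | C1 α allylic alcohol from 24 | O[C@@H]1C(CC(=O)OC)=C[C@@H](O[Si](C)(C)C(C)(C)C)[C@H](C)[C@@](O[Si](C)(C)C)(COc2ccc(OC)cc2)[C@@H]1O[Si](CC)(CC)CC
F3 | step 15 | β,γ-unsaturated γ-lactone (C2=C3) | C1C(=O)O[C@@H]2C1=C[C@@H](O[Si](C)(C)C(C)(C)C)[C@H](C)[C@@](O[Si](C)(C)C)(COc3ccc(OC)cc3)[C@@H]2O[Si](CC)(CC)CC
F4 | step 15 | butenolide (double bond between C2 and the lactone α-carbon) | C1(=O)O[C@@H]2C(=C1)C[C@@H](O[Si](C)(C)C(C)(C)C)[C@H](C)[C@@](O[Si](C)(C)C)(COc3ccc(OC)cc3)[C@@H]2O[Si](CC)(CC)CC
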